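Cedar and oak differ in reagent and in time, and I compare them through the earlier runs.

common to all: substrate 0.20 M
- west: reagent 0.69 equiv; run made earlier
- north-west: reagent 0.86 equiv; run made earlier
- south-east: reagent 1.1 equiv; run made earlier
- cedar: reagent 1.00 equiv; time 2.0 h
- oak: reagent 0.670 equiv; time 3.0 h

| run | time / min | target / % |
|---|---|---|
| west | 6.00 | 0.1 |
| west | 12.0 | 0 |
| west | 25.0 | 1.0 |
| west | 40.0 | 2.4 |
| west | 80.0 | 6.0 |
| north-west | 15.0 | 0 |
| north-west | 30.0 | 1.2 |
| north-west | 50.0 | 4.4 |
| north-west | 60.0 | 6.7 |
| north-west | 80.0 | 8.0 |
| south-east | 8.00 | 0 |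
| south-east | 20.0 | 1.7 |
| south-east | 40.0 | 5.3 |
| south-east | 60.0 | 8.6 |
| south-east | 80.0 | 12.3 |

(scatter of a reading: 0.5 percentage points)

- the winner by amount of target, in percent of the substrate charged; "neither" if no more than 2 percentage points parts them (cedar / oak / neither)
- how much target is there at the end, in percent of the substrate charged: cedar
- how much target is there at the end, in percent of the substrate charged: oak



I read the flask as a ladder of times. The first rung is the lag (induction period). The south-east run climbs by 0.00177 min⁻¹, as a fraction of the substrate charged, and that line drawn back meets zero at 10.4 min.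

The second rung is the straight stretch. The west run climbs by 9.09 × 10⁻⁴ min⁻¹. Comparing the two slopes gives the apparent reagent order, the exponent n with which target follows the reagent charge at fixed c(substrate): 1.42.

Scaled by n, the slope is 0.00154 min⁻¹ for cedar and 8.72 × 10⁻⁴ min⁻¹ for oak.

The last rung is the drain. At its slope and at one reagent per target, cedar's reagent would last 648 min, longer than its 2.0 h, so I expect a bend, not a stop.

My first round gives 16.9% for cedar and 14.8% for oak. For the second round I assume one reagent per target, so mean reagent falls by half of that answer, and the slope falls with power n. For cedar this gives 14.9%. For oak, reckoned on its own charge, it gives 12.5%. The gap between the two is 2.4 percentage points.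

The forecast, higher than mine on both flasks, says cedar, with 15.7% and 13.2%: “Cedar is probably ahead, but only slightly beyond the 2-point margin.”

The flask gives cedar, with cedar at 15.3% and oak at 9.64%.

    substrate ⇌ intermediate A (K = 1.20, k = 0.560 h⁻¹)
    substrate + reagent → intermediate B (k = 3.80 L mol⁻¹ h⁻¹)
    intermediate B → intermediate C (k = 4.20 h⁻¹)
    reagent + intermediate C ⇌ target (K = 11.0 L mol⁻¹, k = 6.20 L mol⁻¹ h⁻¹)
    reagent + target → over-reaction product (k = 0.360 L mol⁻¹ h⁻¹)

In cedar at 2.00 h, intermediate C is made 1.83 times as fast as it is used up, each step taken net, and it stands at 28.4% beside 15.3% target. In oak at 3.00 h, it stands at 28.0% beside 9.64% target. At a fixed time, n still carries: oak scaled up to the north-west charge gives 13.8%, and that charge left for 3.0 h holds 14.2%. Cedar scaled down to the west charge gives 9.02%, and that charge left for 2.0 h holds 8.60%.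

(All runs were generated by integration from invented constants; scatter was added.)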